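A molecule of coupling partner cannot both couple and be lost, so each one meets a fork. Two times stand there: its time to couple with substrate and its time to be lost. Their ratio is the odds of coupling, a selectivity factor. Each plateau gives these odds, read with coupling partner as limiting reagent.

| setting | elm | alder | birch | maple | Friday's | Monday's | Tuesday's | Sunday's |
|---|---|---|---|---|---|---|---|---|
| substrate | 23 mM | 23 mM | 23 mM | 12 mM | 23 mM | 23 mM | 23 mM (fed, over 6.0 min) | 23 mM (fed, over 25 min) |
| coupling partner | 0.70 equiv | 0.35 equiv | 0.52 equiv | 0.70 equiv | 0.700 equiv | 0.700 equiv (fed, over 25 min) | 0.700 equiv | 0.700 equiv |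
| remark | run made earlier | run made earlier | run made earlier | run made earlier | everything together at the start | all else is in the flask from the start; the feed brings no volume worth counting | all else is in the flask from the start; the feed brings no volume worth counting | all else is in the flask from the start; the feed brings no volume worth counting |
| time |  |  |  |  | 2.0 h | 2.0 h | 2.0 h | 2.0 h |

- elm (time / min: product / %): 10.0: 15.2; 15.0: 19.2; 25.0: 28.2; 40.0: 35.6; 80.0: 43.7; 120: 43.7
- alder (time / min: product / %): 20.0: 16.6; 40.0: 24.0; 60.0: 26.2; 80.0: 25.6; 90.0: 24.8; 120: 24.9
- birch (time / min: product / %): 10.0: 12.2; 15.0: 17.0; 25.0: 24.0; 40.0: 30.7; 80.0: 33.4; 120: 34.6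
- maple (time / min: product / %): 10.0: 11.4; 30.0: 24.5; 60.0: 34.8; 80.0: 37.8; 120: 38.8

(standard deviation of a reading: 0.5 percentage points)



* the best flask by amount of product, in percent of the substrate charged; "all alike" if 1.5 percentage points covers them all (Friday's / Monday's / Tuesday's / Sunday's / all alike)
* amount of product at the end, in percent of the substrate charged, Friday's
* amount of product at the end, in percent of the substrate charged, Monday's
* amount of product at the end, in percent of the substrate charged, Tuesday's
* amount of product at the end, in percent of the substrate charged, Sunday's

The elm plateau gives a share of partner reaching product: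

f = 62.4%, odds = f/(1 − f) = 1.66

Call these the reduced odds: a run's odds brought to elm's charge by dividing by that run's √([substrate] charged ÷ equivalents) and multiplying by elm's. The other runs then read:

maple 1.72, alder 1.74, birch 1.71

These readings lie close together, so the odds are taken to follow [substrate]/√[coupling partner]. The reckoning here then gives an order, not numbers. Friday's repeats elm. Monday's feed holds [coupling partner] low early and should beat it. Substrate feeds hold [substrate] low and should fall short, Tuesday's less than Sunday's, since its feed lasts 6.0 min against 25 min.

The forecast gives 43.9%, 45.2%, 41.9% and 36.8% for Friday's, Monday's, Tuesday's and Sunday's, with Monday's “nominally best, but only narrowly”.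

The flasks give 43.6%, 45.8%, 41.8% and 36.8%, and the best is Monday's.

    substrate + coupling partner → product, rate k1*[substrate]*[coupling partner]^0.5 (k = 0.00229 M⁻⁰·⁵ s⁻¹)
    substrate ⇌ dormant form (K = 0.440, k = 2.14 × 10⁻⁵ s⁻¹)
    coupling partner → decomposed reagent (k = 3.10 × 10⁻⁴ s⁻¹)

Monday's odds come out higher than elm's 1.66:

1.89

The neighbour flask, fed like Monday's at the same equivalents, holds 5.8 mM of substrate. The same square root carries the odds over:

odds = 0.947, product = 34.1%

That neighbour flask gives 34.2%.

(All runs are calculated for substances that don't exist, and the scatter is random.)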